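Labels: rings A and C form the upper chroman (O1, C2, C3, C4, C4a to C8a). Ring B is its 3-aryl group, ring D is the aryl group on C4 (D1 bound to C4), and rings E and F form the lower chroman (primed atoms).
Retrosynthetic cuts, in order: the four phenolic O-benzyl masks, the D5–C3' bond (through the C3'=C4' olefin), the heteroatom handles at D5 and D2, O1–C8a of ring C, and finally C3–C4.
Enabling feature: C4 carries ring A (oxygen on the ortho carbon C8a and on the para carbon C7) and ring D (oxygen on ortho D2 and on para D4). Both arenes have the same 2,4-dioxygenated pattern, so C4 can begin as a prochiral CH bearing two identical 2-bromo-4-benzyloxyphenyl groups beside C3.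
Forward: the ring B arylacetyl imide and a symmetric benzhydryl ether give C3–C4, and reduction frees the C2 alcohol. Copper then closes ring C on one bromoarene, and the other bromine becomes the D2 oxygen, which steers bromination to D5. A separately built ring E/F chromenyl boronate is coupled, C3'=C4' is hydrogenated and the benzyl groups are removed.
Stereochemistry: C3 (R) comes from (R)-4-benzyloxazolidinone in an Evans alkylation. C4 (S, trans) comes from C3 through the choice between the two diastereotopic bromoarenes. C3' (R) comes from a chiral iridium catalyst.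

Key step: step 11

Assumption: the ligand antipode used in step 20 is the one that reduces simple 3-aryl-2H-chromenes to (3R)-3-arylchromanes, and the distant C3 and C4 centres are taken not to override the catalyst.

Step 1
Reactants: 1 2-hydroxy-4,5-dimethoxybenzaldehyde
Product: 2 2-(benzyloxy)-4,5-dimethoxybenzaldehyde
Conditions: BnBr, K2CO3, DMF, rt
Reagents that add atoms: benzyl bromide, BrCc1ccccc1
Why: Williamson etherification of the phenoxide of 1 with a benzylic bromide, benzyl being chosen so that all phenol masks of the route fall together in the final hydrogenolysis.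

Step 2
Reactants: 2 2-(benzyloxy)-4,5-dimethoxybenzaldehyde
Product: 4 [2-(benzyloxy)-4,5-dimethoxyphenyl]acetonitrile, via formamide adduct 3 (not isolated)
Conditions: TosMIC, t-BuOK, DME, −30 °C; then MeOH, reflux
Reagents that add atoms: tosylmethyl isocyanide (TosMIC), Cc1ccc(cc1)S(=O)(=O)C[N+]#[C-]
Why: Van Leusen reductive cyanation, in which the TosMIC anion adds to the aldehyde and rearranges through an oxazoline to formamide 3, which methanolic base deformylates and desulfinates, so the aldehyde carbon becomes the benzylic CH2 of the nitrile without passing through an acid-labile electron-rich benzyl halide.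

Step 3
Reactants: 4 [2-(benzyloxy)-4,5-dimethoxyphenyl]acetonitrile
Product: 5 [2-(benzyloxy)-4,5-dimethoxyphenyl]acetic acid
Conditions: KOH, EtOH–H2O, reflux; then aq HCl
Reagents that add atoms: potassium hydroxide, [K+].[OH-]; water, O
Why: Basic nitrile hydrolysis, to which aryl methyl and aryl benzyl ethers are inert.

Step 4
Reactants: 5 [2-(benzyloxy)-4,5-dimethoxyphenyl]acetic acid; 6 (4R)-4-benzyl-1,3-oxazolidin-2-one
Product: 8 (4R)-4-benzyl-3-{[2-(benzyloxy)-4,5-dimethoxyphenyl]acetyl}-1,3-oxazolidin-2-one, via mixed pivalic anhydride 7 (not isolated)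
Conditions: PivCl, Et3N, THF, −20 °C; then 6, LiCl, −20 °C → rt
Reagents that add atoms: none
Why: N-Acylation of an Evans oxazolidinone through the mixed pivalic anhydride (LiCl and Et3N variant), in which the auxiliary attacks the unhindered arylacetyl carbonyl and its own stereocentre is not touched.

Step 5
Reactants: 9 3-bromophenol
Product: 10 1-(benzyloxy)-3-bromobenzene
Conditions: BnBr, K2CO3, acetone, reflux
Reagents that add atoms: benzyl bromide, BrCc1ccccc1
Why: Williamson etherification of a simple phenol.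

Step 6
Reactants: 10 1-(benzyloxy)-3-bromobenzene
Product: 11 4-(benzyloxy)-2-bromo-1-iodobenzene
Conditions: NIS, TFA (10 mol %), MeCN, rt, dark
Reagents that add atoms: N-iodosuccinimide, O=C1CCC(=O)N1I
Why: Electrophilic aromatic iodination with acid-activated NIS, directed para to the benzyloxy group (the carbon next to bromine) as is usual for 3-haloaryl ethers, while the unactivated phenyl ring of the benzyl group does not react.

Step 7
Reactants: 11 4-(benzyloxy)-2-bromo-1-iodobenzene (two equivalents)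
Product: 14 bis[4-(benzyloxy)-2-bromophenyl]methanol, via arylmagnesium chloride 12 (not isolated), via 4-(benzyloxy)-2-bromobenzaldehyde 13 (not isolated)
Conditions: i-PrMgCl, THF, −40 °C; HCO2Et (0.48 equiv), −40 → 0 °C; aq NH4Cl
Reagents that add atoms: ethyl formate, CCOC=O
Why: Iodine–magnesium exchange takes only the weaker C–I bond, at −40 °C the 2-bromoaryl Grignard reagent does not collapse to an aryne, and its double addition to ethyl formate through aldehyde 13 gives a benzhydrol whose two arenes are identical by construction.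

Step 8
Reactants: 14 bis[4-(benzyloxy)-2-bromophenyl]methanol
Product: 15 bis[4-(benzyloxy)-2-bromophenyl]methyl methyl ether
Conditions: MeOH–CH2Cl2, TsOH·H2O (2 mol %), rt
Reagents that add atoms: methanol, CO
Why: Acid-catalysed SN1 etherification through the benzhydryl cation stabilised by two para-benzyloxy groups, driven by the excess of methanol.

Step 9
Reactants: 8 (4R)-4-benzyl-3-{[2-(benzyloxy)-4,5-dimethoxyphenyl]acetyl}-1,3-oxazolidin-2-one; 15 bis[4-(benzyloxy)-2-bromophenyl]methyl methyl ether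
Product: 17 (4R)-4-benzyl-3-{(2R)-2-[2-(benzyloxy)-4,5-dimethoxyphenyl]-3,3-bis[4-(benzyloxy)-2-bromophenyl]propanoyl}-1,3-oxazolidin-2-one, via chlorotitanium (Z)-enolate 16 (not isolated)
Conditions: TiCl4 (1.1 equiv), i-Pr2NEt (1.15 equiv), CH2Cl2, 0 °C; then 15, TiCl4 (1.0 equiv), −78 → −20 °C
Reagents that add atoms: none
Why: Evans alkylation of a chelated chlorotitanium (Z)-enolate with an SN1 electrophile, in which TiCl4 ionises 15 to the doubly para-alkoxy-stabilised benzhydryl cation and this is captured on the enolate face away from the benzyl group of the (R)-auxiliary, which sets the future C3 as R, while the neighbouring new CH carries two identical arenes and is not yet stereogenic.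

Step 10
Reactants: 17 (4R)-4-benzyl-3-{(2R)-2-[2-(benzyloxy)-4,5-dimethoxyphenyl]-3,3-bis[4-(benzyloxy)-2-bromophenyl]propanoyl}-1,3-oxazolidin-2-one
Product: 18 (2R)-2-[2-(benzyloxy)-4,5-dimethoxyphenyl]-3,3-bis[4-(benzyloxy)-2-bromophenyl]propan-1-ol
Conditions: LiBH4, H2O (1.1 equiv), THF–Et2O, 0 °C
Reagents that add atoms: none
Why: Reductive cleavage of the N-acyl oxazolidinone with LiBH4 and one equivalent of water, a weakly basic hydride source that attacks the exocyclic carbonyl, should leave the α-aryl centre unepimerised and does not touch aryl bromides or ethers.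

Step 11
Reactants: 18 (2R)-2-[2-(benzyloxy)-4,5-dimethoxyphenyl]-3,3-bis[4-(benzyloxy)-2-bromophenyl]propan-1-ol
Product: 19 (3R,4S)-7-(benzyloxy)-3-[2-(benzyloxy)-4,5-dimethoxyphenyl]-4-[4-(benzyloxy)-2-bromophenyl]chromane (3,4-trans)
Conditions: CuI (10 mol %), 3,4,7,8-tetramethyl-1,10-phenanthroline (20 mol %), Cs2CO3 (2 equiv), toluene (0.02 M), 100 °C
Reagents that add atoms: none
Why: Cs2CO3 turns the C2 hydroxyl into its alkoxide, which binds phenanthroline-ligated monovalent copper; the copper alkoxide inserts into one ortho C–Br bond to give a seven-membered aryl alkoxide of trivalent copper, and reductive elimination forms O1–C8a and returns monovalent copper. The closest known reactions are the intramolecular Ullmann-type etherification of 3-(2-bromoaryl)propan-1-ols to chromanes and the copper- or palladium-catalysed desymmetrising O-arylation of alcohols flanked by two 2-haloaryl groups. Ring C closes as a six-membered ring at the sp2 carbon C8a, formally 6-exo with respect to the departing bromide, the tether being O1–C2–C3–C4–C4a. C4 becomes a stereocentre only in this event and is controlled by C3: the C3–C4 rotamer with H3 and H4 antiperiplanar has the fewest gauche aryl contacts, only one of its two bromoarenes lies gauche to the CH2O–Cu arm, and insertion into that one places ring B and the spectator aryl group both pseudo-equatorial, which is the trans (3R,4S) chromane. The step needs group selectivity between two constitutionally identical, diastereotopic aryl bromides, which this conformational bias should secure, and it must stop after one coupling, which is secured because the molecule has a single hydroxyl group and the reaction is run dilute. Copper is preferred to palladium because its primary alkoxides resist β-hydride elimination, so neither oxidation at C2 nor reduction of the surviving bromide, the marker of the future D2 oxygen, should interfere.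

Step 12
Reactants: 19 (3R,4S)-7-(benzyloxy)-3-[2-(benzyloxy)-4,5-dimethoxyphenyl]-4-[4-(benzyloxy)-2-bromophenyl]chromane
Product: 22 5-(benzyloxy)-2-{(3R,4R)-7-(benzyloxy)-3-[2-(benzyloxy)-4,5-dimethoxyphenyl]chroman-4-yl}phenol (3,4-trans), via aryllithium 20 (not isolated), via dimethyl arylboronate 21 (not isolated)
Conditions: n-BuLi, THF, −78 °C; B(OMe)3, −78 °C → rt; 30% H2O2, aq NaOH, 0 °C
Reagents that add atoms: hydrogen peroxide, OO
Why: Bromine–lithium exchange is indifferent to the steric shielding by C4 and outruns deprotonation at −78 °C, and borate capture followed by the 1,2-aryl shift of the peroxide adduct (boronate oxidation) puts the hydroxyl group exactly where bromine stood, with C3 and C4 untouched and the C4 descriptor changing to R through CIP ranking only.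

Step 13
Reactants: 22 5-(benzyloxy)-2-{(3R,4R)-7-(benzyloxy)-3-[2-(benzyloxy)-4,5-dimethoxyphenyl]chroman-4-yl}phenol
Product: 23 5-(benzyloxy)-4-bromo-2-{(3R,4R)-7-(benzyloxy)-3-[2-(benzyloxy)-4,5-dimethoxyphenyl]chroman-4-yl}phenol (3,4-trans)
Conditions: NBS (1.0 equiv), CH2Cl2–MeCN, −40 °C, dark
Reagents that add atoms: N-bromosuccinimide, O=C1CCC(=O)N1Br
Why: Electrophilic aromatic bromination of a phenol, in which D5 is para to the only free hydroxyl group and ortho to the D4 benzyloxy group and should be the most nucleophilic carbon present, D3 is wedged between two oxygens, and rings A and B carry ether donors only, so one equivalent of NBS at low temperature should stop at the D5 monobromide.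

Step 14
Reactants: 23 5-(benzyloxy)-4-bromo-2-{(3R,4R)-7-(benzyloxy)-3-[2-(benzyloxy)-4,5-dimethoxyphenyl]chroman-4-yl}phenol
Product: 24 (3R,4S)-7-(benzyloxy)-4-[4-(benzyloxy)-5-bromo-2-methoxyphenyl]-3-[2-(benzyloxy)-4,5-dimethoxyphenyl]chromane (3,4-trans)
Conditions: MeI, K2CO3, DMF, rt
Reagents that add atoms: iodomethane, CI
Why: Williamson methylation of the only free phenol installs the D2 methoxy group of the target, and the C4 descriptor returns to S through CIP ranking only.

Step 15
Reactants: 25 2,4-dihydroxybenzaldehyde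
Product: 26 4-(benzyloxy)-2-hydroxybenzaldehyde
Conditions: BnBr (1.0 equiv), NaHCO3, MeCN, reflux
Reagents that add atoms: benzyl bromide, BrCc1ccccc1
Why: Regioselective Williamson etherification, because the 2-hydroxyl is tied up in a hydrogen bond to the aldehyde and is less acidic, so a weak base and one equivalent of benzyl bromide alkylate only the 4-hydroxyl.

Step 16
Reactants: 26 4-(benzyloxy)-2-hydroxybenzaldehyde
Product: 27 7-(benzyloxy)-2H-chromene
Conditions: H2C=CHPPh3Br, DBU, MeCN, reflux
Reagents that add atoms: vinyltriphenylphosphonium bromide, C=C[P+](c1ccccc1)(c1ccccc1)c1ccccc1.[Br-]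
Why: Schweizer chromene synthesis, in which the phenoxide adds to the vinylphosphonium salt (oxa-Michael addition) and the resulting ylide closes ring F by an intramolecular Wittig reaction with the neighbouring aldehyde.

Step 17
Reactants: 27 7-(benzyloxy)-2H-chromene
Product: 29 7-(benzyloxy)-3-bromo-2H-chromene, via trans-3,4-dibromochroman 28 (not isolated)
Conditions: Br2 (1.0 equiv), CH2Cl2, −78 °C; then DBU, −78 °C → rt
Reagents that add atoms: bromine, BrBr
Why: Bromination–dehydrobromination, in which bromine adds to the electron-rich styrene-type C3'=C4' bond faster than it substitutes ring E at −78 °C and the base then removes HBr through loss of the labile benzylic C4' bromide and of H3', leaving the vinylic bromide at C3'.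

Step 18
Reactants: 29 7-(benzyloxy)-3-bromo-2H-chromene
Product: 30 2-[7-(benzyloxy)-2H-chromen-3-yl]-4,4,5,5-tetramethyl-1,3,2-dioxaborolane
Conditions: B2pin2, PdCl2(dppf) (3 mol %), KOAc, dioxane, 80 °C
Reagents that add atoms: bis(pinacolato)diboron, CC1(C)OB(OC1(C)C)B1OC(C)(C)C(C)(C)O1
Why: Miyaura borylation of an alkenyl bromide, in which the weak base KOAc suppresses homocoupling and the allylic aryl ether is inert.

Step 19
Reactants: 24 (3R,4S)-7-(benzyloxy)-4-[4-(benzyloxy)-5-bromo-2-methoxyphenyl]-3-[2-(benzyloxy)-4,5-dimethoxyphenyl]chromane; 30 2-[7-(benzyloxy)-2H-chromen-3-yl]-4,4,5,5-tetramethyl-1,3,2-dioxaborolane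
Product: 31 (3R,4S)-7-(benzyloxy)-4-{4-(benzyloxy)-5-[7-(benzyloxy)-2H-chromen-3-yl]-2-methoxyphenyl}-3-[2-(benzyloxy)-4,5-dimethoxyphenyl]chromane
Conditions: Pd(OAc)2 (3 mol %), SPhos (6 mol %), K3PO4, toluene–H2O, 80 °C
Reagents that add atoms: none
Why: Suzuki–Miyaura coupling between two sp2 carbons, in which the electron-rich biaryl phosphine promotes insertion of zerovalent palladium into the electron-rich ortho-alkoxy C–Br bond at D5 and no stereocentre is involved.

Step 20
Reactants: 31 (3R,4S)-7-(benzyloxy)-4-{4-(benzyloxy)-5-[7-(benzyloxy)-2H-chromen-3-yl]-2-methoxyphenyl}-3-[2-(benzyloxy)-4,5-dimethoxyphenyl]chromane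
Product: 32 (3R,4S)-7-(benzyloxy)-4-{4-(benzyloxy)-5-[(3R)-7-(benzyloxy)chroman-3-yl]-2-methoxyphenyl}-3-[2-(benzyloxy)-4,5-dimethoxyphenyl]chromane
Conditions: [Ir(cod)(Cy2P-ThrePHOX)][B(3,5-(CF3)2C6H3)4] (2 mol %, ligand antipode giving 3R), H2 (50 bar), CH2Cl2, rt
Reagents that add atoms: none
Why: Iridium-catalysed asymmetric hydrogenation of an unfunctionalised trisubstituted olefin with a chiral N,P ligand, a reaction known for 3-aryl-2H-chromenes, in which the catalyst selects the olefin face and sets C3' as R, C3 and C4 are too remote to interfere, and benzyl ethers are not cleaved by this homogeneous catalyst.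

Step 21
Reactants: 32 (3R,4S)-7-(benzyloxy)-4-{4-(benzyloxy)-5-[(3R)-7-(benzyloxy)chroman-3-yl]-2-methoxyphenyl}-3-[2-(benzyloxy)-4,5-dimethoxyphenyl]chromane
Product: 33 (3R,4S)-4-{4-hydroxy-5-[(3R)-7-hydroxychroman-3-yl]-2-methoxyphenyl}-3-(2-hydroxy-4,5-dimethoxyphenyl)chroman-7-ol (CNP0217096.1)
Conditions: H2 (1 atm), 10% Pd/C, THF–MeOH, rt
Reagents that add atoms: none
Why: Hydrogenolysis of the four aryl benzyl ethers over palladium on carbon, which leaves the methyl ethers, both pyran rings and the three stereocentres alone because none of them holds a benzylic C–O bond.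

Compound list
1 | 2-hydroxy-4,5-dimethoxybenzaldehyde | COc1cc(O)c(C=O)cc1OC | starting material
2 | 2-(benzyloxy)-4,5-dimethoxybenzaldehyde | COc1cc(OCc2ccccc2)c(C=O)cc1OC | intermediate
3 | N-{2-[2-(benzyloxy)-4,5-dimethoxyphenyl]-1-[(4-methylphenyl)sulfonyl]ethenyl}formamide (present as its potassium salt, olefin geometry of no consequence) | COc1cc(OCc2ccccc2)c(C=C(NC=O)S(=O)(=O)c2ccc(C)cc2)cc1OC | intermediate
4 | [2-(benzyloxy)-4,5-dimethoxyphenyl]acetonitrile | COc1cc(OCc2ccccc2)c(CC#N)cc1OC | intermediate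
5 | [2-(benzyloxy)-4,5-dimethoxyphenyl]acetic acid | COc1cc(OCc2ccccc2)c(CC(=O)O)cc1OC | intermediate
6 | (4R)-4-benzyl-1,3-oxazolidin-2-one | O=C1N[C@H](Cc2ccccc2)CO1 | starting material
7 | [2-(benzyloxy)-4,5-dimethoxyphenyl]acetic pivalic anhydride | COc1cc(OCc2ccccc2)c(CC(=O)OC(=O)C(C)(C)C)cc1OC | intermediate
8 | (4R)-4-benzyl-3-{[2-(benzyloxy)-4,5-dimethoxyphenyl]acetyl}-1,3-oxazolidin-2-one | COc1cc(OCc2ccccc2)c(CC(=O)N2[C@H](Cc3ccccc3)COC2=O)cc1OC | intermediate
9 | 3-bromophenol | Oc1cccc(Br)c1 | starting material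
10 | 1-(benzyloxy)-3-bromobenzene | Brc1cccc(OCc2ccccc2)c1 | intermediate
11 | 4-(benzyloxy)-2-bromo-1-iodobenzene | Ic1ccc(OCc2ccccc2)cc1Br | intermediate
12 | [4-(benzyloxy)-2-bromophenyl]magnesium chloride | Cl[Mg]c1ccc(OCc2ccccc2)cc1Br | intermediate
13 | 4-(benzyloxy)-2-bromobenzaldehyde | O=Cc1ccc(OCc2ccccc2)cc1Br | intermediate
14 | bis[4-(benzyloxy)-2-bromophenyl]methanol | OC(c1ccc(OCc2ccccc2)cc1Br)c1ccc(OCc2ccccc2)cc1Br | intermediate
15 | bis[4-(benzyloxy)-2-bromophenyl]methyl methyl ether | COC(c1ccc(OCc2ccccc2)cc1Br)c1ccc(OCc2ccccc2)cc1Br | intermediate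
16 | trichlorotitanium (Z)-enolate of imide 8 | COc1cc(OCc2ccccc2)c(/C=C(\O[Ti](Cl)(Cl)Cl)N2[C@H](Cc3ccccc3)COC2=O)cc1OC | intermediate
17 | (4R)-4-benzyl-3-{(2R)-2-[2-(benzyloxy)-4,5-dimethoxyphenyl]-3,3-bis[4-(benzyloxy)-2-bromophenyl]propanoyl}-1,3-oxazolidin-2-one | COc1cc(OCc2ccccc2)c([C@H](C(=O)N2[C@H](Cc3ccccc3)COC2=O)C(c2ccc(OCc3ccccc3)cc2Br)c2ccc(OCc3ccccc3)cc2Br)cc1OC | intermediate
18 | (2R)-2-[2-(benzyloxy)-4,5-dimethoxyphenyl]-3,3-bis[4-(benzyloxy)-2-bromophenyl]propan-1-ol | COc1cc(OCc2ccccc2)c([C@H](CO)C(c2ccc(OCc3ccccc3)cc2Br)c2ccc(OCc3ccccc3)cc2Br)cc1OC | intermediate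
19 | (3R,4S)-7-(benzyloxy)-3-[2-(benzyloxy)-4,5-dimethoxyphenyl]-4-[4-(benzyloxy)-2-bromophenyl]chromane (3,4-trans) | COc1cc(OCc2ccccc2)c([C@@H]2COc3cc(OCc4ccccc4)ccc3[C@H]2c2ccc(OCc3ccccc3)cc2Br)cc1OC | intermediate
20 | (3R,4R)-7-(benzyloxy)-3-[2-(benzyloxy)-4,5-dimethoxyphenyl]-4-[4-(benzyloxy)-2-lithiophenyl]chromane (3,4-trans) | COc1cc(OCc2ccccc2)c([C@@H]2COc3cc(OCc4ccccc4)ccc3[C@H]2c2ccc(OCc3ccccc3)cc2[Li])cc1OC | intermediate
21 | dimethyl (5-(benzyloxy)-2-{(3R,4R)-7-(benzyloxy)-3-[2-(benzyloxy)-4,5-dimethoxyphenyl]chroman-4-yl}phenyl)boronate (3,4-trans) | COc1cc(OCc2ccccc2)c([C@@H]2COc3cc(OCc4ccccc4)ccc3[C@H]2c2ccc(OCc3ccccc3)cc2B(OC)OC)cc1OC | intermediate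
22 | 5-(benzyloxy)-2-{(3R,4R)-7-(benzyloxy)-3-[2-(benzyloxy)-4,5-dimethoxyphenyl]chroman-4-yl}phenol (3,4-trans) | COc1cc(OCc2ccccc2)c([C@@H]2COc3cc(OCc4ccccc4)ccc3[C@H]2c2ccc(OCc3ccccc3)cc2O)cc1OC | intermediate
23 | 5-(benzyloxy)-4-bromo-2-{(3R,4R)-7-(benzyloxy)-3-[2-(benzyloxy)-4,5-dimethoxyphenyl]chroman-4-yl}phenol (3,4-trans) | COc1cc(OCc2ccccc2)c([C@@H]2COc3cc(OCc4ccccc4)ccc3[C@H]2c2cc(Br)c(OCc3ccccc3)cc2O)cc1OC | intermediate
24 | (3R,4S)-7-(benzyloxy)-4-[4-(benzyloxy)-5-bromo-2-methoxyphenyl]-3-[2-(benzyloxy)-4,5-dimethoxyphenyl]chromane (3,4-trans) | COc1cc(OCc2ccccc2)c([C@@H]2COc3cc(OCc4ccccc4)ccc3[C@H]2c2cc(Br)c(OCc3ccccc3)cc2OC)cc1OC | intermediate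
25 | 2,4-dihydroxybenzaldehyde | O=Cc1ccc(O)cc1O | starting material
26 | 4-(benzyloxy)-2-hydroxybenzaldehyde | O=Cc1ccc(OCc2ccccc2)cc1O | intermediate
27 | 7-(benzyloxy)-2H-chromene | C1=Cc2ccc(OCc3ccccc3)cc2OC1 | intermediate
28 | (±)-trans-7-(benzyloxy)-3,4-dibromochromane (one enantiomer drawn) | Br[C@@H]1COc2cc(OCc3ccccc3)ccc2[C@H]1Br | intermediate
29 | 7-(benzyloxy)-3-bromo-2H-chromene | BrC1=Cc2ccc(OCc3ccccc3)cc2OC1 | intermediate
30 | 2-[7-(benzyloxy)-2H-chromen-3-yl]-4,4,5,5-tetramethyl-1,3,2-dioxaborolane | CC1(C)OB(OC1(C)C)C1=Cc2ccc(OCc3ccccc3)cc2OC1 | intermediate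
31 | (3R,4S)-7-(benzyloxy)-4-{4-(benzyloxy)-5-[7-(benzyloxy)-2H-chromen-3-yl]-2-methoxyphenyl}-3-[2-(benzyloxy)-4,5-dimethoxyphenyl]chromane | COc1cc(OCc2ccccc2)c([C@@H]2COc3cc(OCc4ccccc4)ccc3[C@H]2c2cc(C3=Cc4ccc(OCc5ccccc5)cc4OC3)c(OCc3ccccc3)cc2OC)cc1OC | intermediate
32 | (3R,4S)-7-(benzyloxy)-4-{4-(benzyloxy)-5-[(3R)-7-(benzyloxy)chroman-3-yl]-2-methoxyphenyl}-3-[2-(benzyloxy)-4,5-dimethoxyphenyl]chromane | COc1cc(OCc2ccccc2)c([C@@H]2COc3cc(OCc4ccccc4)ccc3[C@H]2c2cc([C@@H]3COc4cc(OCc5ccccc5)ccc4C3)c(OCc3ccccc3)cc2OC)cc1OC | intermediate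
33 | (3R,4S)-4-{4-hydroxy-5-[(3R)-7-hydroxychroman-3-yl]-2-methoxyphenyl}-3-(2-hydroxy-4,5-dimethoxyphenyl)chroman-7-ol (CNP0217096.1) | COc1cc(O)c([C@@H]2COc3cc(O)ccc3[C@H]2c2cc([C@@H]3COc4cc(O)ccc4C3)c(O)cc2OC)cc1OC | target

Total steps: 21. Longest linear sequence: 13 (steps 1–4, 9–14 and 19–21; the line from 3-bromophenol through steps 5–8 is equally long).

Steps most likely to fail

Step 9. The C3–C4 bond joins two heavily ortho-substituted carbons, so capture of the cation by the enolate may be slow. The cation could then be lost to Friedel–Crafts attack on the electron-rich arenes, and long contact with TiCl4 could strip benzyl ethers. The fallback replaces the stoichiometric titanium enolate with a catalytic nickel enolate of a thioimide.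
- It sets out from acid 5, which is condensed with commercial (4R)-4-isopropyl-1,3-thiazolidine-2-thione (EDC·HCl, DMAP, CH2Cl2) to give the N-arylacetyl thiazolidinethione F1.
- This is alkylated with ether 15 under (Me3P)2NiCl2 catalysis (TESOTf, 2,6-lutidine, CH2Cl2, −20 °C) to give the alkylated thioimide F2. This direct SN1-type alkylation is established for diarylmethyl methyl ethers and is free of strong Lewis acid.
- NaBH4 in THF–H2O releases the easily displaced auxiliary, and the route is rejoined at alcohol 18.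

Step 11. Discrimination between the two diastereotopic bromoarenes may be weak, which would erode the trans selectivity. Insertion of copper into the hindered C–Br bond may also be sluggish, so that protodebromination competes. The fallback forms the same pyran ring at its other C–O bond (O1–C2) by an SN2 reaction.
- It sets out from alcohol 18, whose two bromides are exchanged by double Miyaura borylation (B2pin2, Pd(OAc)2, SPhos, KOAc, dioxane, 90 °C; the weak base leaves the free alcohol alone) to give the bis(pinacol boronate) F3.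
- Oxidation (H2O2, aq NaOH, THF, 0 °C) gives the bis-phenol alcohol F4.
- Mitsunobu cyclisation (PPh3, DIAD, THF, 0 °C) lets one of the two diastereotopic phenols displace the activated primary oxygen. The transition state is a compact six-membered one, where the trans arrangement of ring B and the spectator arene should weigh more than in a seven-membered metallacycle.
- The other phenol is left free, so the route is rejoined at phenol 22 and step 12 is no longer needed.

Step 13. Bromination may also take place at C6 of ring A (para to O1 and ortho to the 7-benzyloxy group), or may run on to polybromides, because the rate advantage of the free phenol over a resorcinol-type diether is finite. The fallback uses an electrophile that attacks phenoxides only.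
- It sets out from phenol 22, which is coupled with benzenediazonium tetrafluoroborate (pyridine–THF, 0 °C) at D5 to give the para-azo phenol F5.
- Methylation (MeI, K2CO3, DMF) gives the azo methyl ether F6.
- Reductive cleavage (Na2S2O4, THF–H2O) gives the D5 aniline F7.
- Diazotisation (NaNO2, TsOH, MeCN–H2O, 0 °C) gives the arenediazonium tosylate F8, which KI converts in the same flask (Sandmeyer-type iodination) into the D5 aryl iodide F9.
- F9 enters the Suzuki–Miyaura coupling with boronate 30 under the conditions of step 19, and the route is rejoined at olefin 31.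

Further compounds
F1 | step 9 | (4R)-3-{[2-(benzyloxy)-4,5-dimethoxyphenyl]acetyl}-4-isopropyl-1,3-thiazolidine-2-thione | COc1cc(OCc2ccccc2)c(CC(=O)N2[C@H](C(C)C)CSC2=S)cc1OC
F2 | step 9 | (4R)-3-{(2R)-2-[2-(benzyloxy)-4,5-dimethoxyphenyl]-3,3-bis[4-(benzyloxy)-2-bromophenyl]propanoyl}-4-isopropyl-1,3-thiazolidine-2-thione | COc1cc(OCc2ccccc2)c([C@H](C(=O)N2[C@H](C(C)C)CSC2=S)C(c2ccc(OCc3ccccc3)cc2Br)c2ccc(OCc3ccccc3)cc2Br)cc1OC
F3 | step 11 | (2R)-2-[2-(benzyloxy)-4,5-dimethoxyphenyl]-3,3-bis[4-(benzyloxy)-2-(4,4,5,5-tetramethyl-1,3,2-dioxaborolan-2-yl)phenyl]propan-1-ol | COc1cc(OCc2ccccc2)c([C@H](CO)C(c2ccc(OCc3ccccc3)cc2B2OC(C)(C)C(C)(C)O2)c2ccc(OCc3ccccc3)cc2B2OC(C)(C)C(C)(C)O2)cc1OC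
F4 | step 11 | (2R)-2-[2-(benzyloxy)-4,5-dimethoxyphenyl]-3,3-bis[4-(benzyloxy)-2-hydroxyphenyl]propan-1-ol | COc1cc(OCc2ccccc2)c([C@H](CO)C(c2ccc(OCc3ccccc3)cc2O)c2ccc(OCc3ccccc3)cc2O)cc1OC
F5 | step 13 | 5-(benzyloxy)-2-{(3R,4R)-7-(benzyloxy)-3-[2-(benzyloxy)-4,5-dimethoxyphenyl]chroman-4-yl}-4-[(E)-phenyldiazenyl]phenol | COc1cc(OCc2ccccc2)c([C@@H]2COc3cc(OCc4ccccc4)ccc3[C@H]2c2cc(/N=N/c3ccccc3)c(OCc3ccccc3)cc2O)cc1OC
F6 | step 13 | (3R,4S)-7-(benzyloxy)-4-{4-(benzyloxy)-2-methoxy-5-[(E)-phenyldiazenyl]phenyl}-3-[2-(benzyloxy)-4,5-dimethoxyphenyl]chromane | COc1cc(OCc2ccccc2)c([C@@H]2COc3cc(OCc4ccccc4)ccc3[C@H]2c2cc(/N=N/c3ccccc3)c(OCc3ccccc3)cc2OC)cc1OC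
F7 | step 13 | 2-(benzyloxy)-5-{(3R,4S)-7-(benzyloxy)-3-[2-(benzyloxy)-4,5-dimethoxyphenyl]chroman-4-yl}-4-methoxyaniline | COc1cc(OCc2ccccc2)c([C@@H]2COc3cc(OCc4ccccc4)ccc3[C@H]2c2cc(N)c(OCc3ccccc3)cc2OC)cc1OC
F8 | step 13 | 2-(benzyloxy)-5-{(3R,4S)-7-(benzyloxy)-3-[2-(benzyloxy)-4,5-dimethoxyphenyl]chroman-4-yl}-4-methoxybenzenediazonium 4-methylbenzenesulfonate | COc1cc(OCc2ccccc2)c([C@@H]2COc3cc(OCc4ccccc4)ccc3[C@H]2c2cc([N+]#N)c(OCc3ccccc3)cc2OC)cc1OC.Cc1ccc(cc1)S(=O)(=O)[O-]
F9 | step 13 | (3R,4S)-7-(benzyloxy)-4-[4-(benzyloxy)-5-iodo-2-methoxyphenyl]-3-[2-(benzyloxy)-4,5-dimethoxyphenyl]chromane | COc1cc(OCc2ccccc2)c([C@@H]2COc3cc(OCc4ccccc4)ccc3[C@H]2c2cc(I)c(OCc3ccccc3)cc2OC)cc1OC
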